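**Plan**

1. Cuts, working back from the target: the tertiary C–OOH bond (ene reaction on a skipped diene), the acetate C–O bond, ring B at C3′=C4′ (metathesis) and C2′–C3′ (vinyl addition), the inter-ring bond C5–C1′ (ester enolate onto a C1–C5 epoxide), the ester C–O bond to an (S)-acid, and the two chain bonds at the trisubstituted alkene (carboalumination–prenylation).
2. Feature used: in ring A (C1–C5; C1 bears OH and CH2OAc, C3 the dienyl chain, C5 ring B) the C1 oxygen is trans to the C5–C1′ bond, while the C1 CH2O arm, the C5–C1′ bond and the C3 chain lie on one face. This is the pattern of a C1–C5 epoxide opened anti by a nucleophile delivered from the C1 CH2O arm; C1′ and C2′ of ring B are then the α-carbon and carbonyl carbon of a δ-lactone.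
3. Forward order: ring A first (cleavage of limonene oxide, aldol re-closure to a cyclopentene), then the chain on the former isopropenyl carbon, then the epoxide, the ester tether and the lactone closure (C5–C1′); ring B is closed last by metathesis, followed by oxidation, acetylation and photooxygenation.
4. Stereochemistry: C3 from (R)-limonene; C1 and C5 from the Sharpless epoxidation (L-(+)-tartrate, anti to the C3 chain) and inversion at C5; C5′ from the resolved (S)-acid; C1′ from the lactone closure (arm on the convex face, equilibratable α-centre); both E alkenes from syn-carboalumination and the ene reaction.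

Key step: step 14

Remark on the chemistry: commercial (+)-limonene 1,2-oxide (cis/trans mixture made from (R)-limonene) is taken as the entry point, since its epoxide centres are erased in step 1.
Remark on the chemistry: the two N-acyl diastereomers of step 11 are assumed to be separable by chromatography.
Numbering: ring A C1–C5 as above; ring B C1′ (on C5), C2′ (C=O), C3′=C4′, C5′ (CH3).

**Route**

Step 1
Reactants: 1 (+)-limonene 1,2-oxide [(4R)-1-methyl-4-(prop-1-en-2-yl)-7-oxabicyclo[4.1.0]heptane, cis/trans mixture]
Product: 3 (3R)-6-oxo-3-(prop-1-en-2-yl)heptanal, via limonene-1,2-diol 2 (not isolated)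
Conditions: H5IO6 (1.1 equiv), THF–H2O, 0 °C → rt
Reagents that add atoms: water, SMILES O
Why: Periodic acid hydrolyses the epoxide to the 1,2-diol and cleaves it (glycol cleavage) without touching the isopropenyl group, and the (R) centre that becomes ring-A C3 is not involved.

Step 2
Reactants: 3 (3R)-6-oxo-3-(prop-1-en-2-yl)heptanal
Product: 5 1-[(4S)-4-(prop-1-en-2-yl)cyclopent-1-en-1-yl]ethan-1-one, via aldol adduct 4 (not isolated)
Conditions: KOH (aq.), Et2O, rt → reflux
Reagents that add atoms: none
Why: Intramolecular aldol condensation under equilibrating hydroxide conditions, in which the ketone enolate on the chain side adds to the aldehyde (5-(enolexo)-exo-trig) and dehydration gives the conjugated acetylcyclopentene; the stereocentre is remote from any acidic position.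

Step 3
Reactants: 5 1-[(4S)-4-(prop-1-en-2-yl)cyclopent-1-en-1-yl]ethan-1-one
Product: 7 (4S)-4-(prop-1-en-2-yl)cyclopent-1-ene-1-carboxylic acid, via tribromomethyl ketone 6 (not isolated)
Conditions: Br2, NaOH (NaOBr preformed), dioxane–H2O, 0 °C; then HCl
Reagents that add atoms: sodium hydroxide, SMILES [Na+].[OH-]
Why: Haloform reaction, in which exhaustive α-bromination of the methyl ketone and hydroxide cleavage of the tribromomethyl ketone give the carboxylate, while the isopropenyl group should be inert to hypobromite at high pH.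

Step 4
Reactants: 7 (4S)-4-(prop-1-en-2-yl)cyclopent-1-ene-1-carboxylic acid
Product: 8 methyl (4S)-4-(prop-1-en-2-yl)cyclopent-1-ene-1-carboxylate
Conditions: MeI, K2CO3, DMF, rt
Reagents that add atoms: iodomethane, SMILES CI
Why: SN2 O-methylation of the carboxylate gives the ester, which keeps the ring alkene electron-poor for the next step.

Step 5
Reactants: 8 methyl (4S)-4-(prop-1-en-2-yl)cyclopent-1-ene-1-carboxylate
Product: 10 methyl (4S)-4-acetylcyclopent-1-ene-1-carboxylate, via secondary ozonide 9 (not isolated)
Conditions: O3 (1.0 equiv), CH2Cl2, −78 °C; then Me2S, −78 °C → rt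
Reagents that add atoms: ozone, SMILES [O-][O+]=O
Why: Ozonolysis with one equivalent of ozone should cleave only the electron-rich 1,1-disubstituted alkene, because the ester-conjugated ring alkene reacts far more slowly.

Step 6
Reactants: 10 methyl (4S)-4-acetylcyclopent-1-ene-1-carboxylate
Product: 12 methyl (4S)-4-{1-[(diethoxyphosphoryl)oxy]ethenyl}cyclopent-1-ene-1-carboxylate, via kinetic lithium enolate 11 (not isolated)
Conditions: LiN(iPr)2 (1.05 equiv), THF, −78 °C (ketone added to base); then ClP(O)(OEt)2, −78 → 0 °C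
Reagents that add atoms: diethyl chlorophosphate, SMILES CCOP(=O)(Cl)OCC
Why: Kinetic deprotonation by the hindered amide occurs at the methyl group and not at the ring methine, so the stereocentre is kept, and O-phosphorylation traps the terminal enolate as the enol phosphate.

Step 7
Reactants: 12 methyl (4S)-4-{1-[(diethoxyphosphoryl)oxy]ethenyl}cyclopent-1-ene-1-carboxylate
Product: 13 diethyl 1-[(1S)-3-(hydroxymethyl)cyclopent-3-en-1-yl]ethenyl phosphate
Conditions: iBu2AlH (2.2 equiv), CH2Cl2, −78 °C
Reagents that add atoms: none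
Why: Diisobutylaluminium hydride reduces the conjugated ester in the 1,2-sense to the allylic alcohol at low temperature, while the enol phosphate should be inert.

Step 8
Reactants: 13 diethyl 1-[(1S)-3-(hydroxymethyl)cyclopent-3-en-1-yl]ethenyl phosphate
Product: 14 [(4S)-4-ethynylcyclopent-1-en-1-yl]methanol
Conditions: LiN(iPr)2 (3.3 equiv), THF, −78 °C → rt
Reagents that add atoms: none
Why: Base-induced β-elimination of diethyl phosphate from the terminal enol phosphate (methyl ketone to terminal alkyne protocol) gives the acetylide, the extra base being taken up by the hydroxyl group and the product alkyne.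

Step 9
Reactants: 14 [(4S)-4-ethynylcyclopent-1-en-1-yl]methanol; 15 prenyl bromide (1-bromo-3-methylbut-2-ene)
Product: 17 {(4S)-4-[(2E)-6-methylhepta-2,5-dien-2-yl]cyclopent-1-en-1-yl}methanol, via alkenylalane 16 (not isolated)
Conditions: AlMe3 (3 equiv), Cp2ZrCl2 (0.25 equiv), CH2Cl2, 0 °C → rt; then 15, Pd(PPh3)4 (5 mol %), THF, rt
Reagents that add atoms: trimethylaluminium, SMILES C[Al](C)C
Why: Negishi carboalumination adds methyl and aluminium syn across the alkyne with aluminium on the terminal carbon, which fixes the E trisubstituted alkene, and allylation of the alkenylalane under zerovalent palladium catalysis at the primary carbon of prenyl bromide gives the skipped diene with retention.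

Step 10
Reactants: 17 {(4S)-4-[(2E)-6-methylhepta-2,5-dien-2-yl]cyclopent-1-en-1-yl}methanol
Product: 18 {(1S,3S,5S)-3-[(2E)-6-methylhepta-2,5-dien-2-yl]-6-oxabicyclo[3.1.0]hexan-1-yl}methanol
Conditions: Ti(OiPr)4 (0.1 equiv), L-(+)-diethyl tartrate (0.12 equiv), t-BuOOH (2 equiv), 4 Å molecular sieves, CH2Cl2, −20 °C
Reagents that add atoms: tert-butyl hydroperoxide, SMILES CC(C)(C)OO
Why: Sharpless asymmetric epoxidation oxidises only the allylic-alcohol alkene, and L-(+)-tartrate directs oxygen to the ring face opposite the C3 chain (also the less hindered face), which sets C1 and C5.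

Step 11
Reactants: 19 racemic 3-methylpent-4-enoic acid; 20 (S)-4-benzyloxazolidin-2-one
Product: 22 (4S)-4-benzyl-3-[(3S)-3-methylpent-4-enoyl]oxazolidin-2-one, via mixed pivalic anhydride 21 (not isolated)
Conditions: Me3CCOCl, Et3N, THF, −20 °C; then LiCl, 20, rt; chromatographic separation of the two diastereomers
Reagents that add atoms: none
Why: N-Acylation of the oxazolidinone through the mixed anhydride gives two diastereomeric imides that differ only at the acyl β-carbon, so the racemate is resolved covalently and the (3S) isomer is taken on.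

Step 12
Reactants: 22 (4S)-4-benzyl-3-[(3S)-3-methylpent-4-enoyl]oxazolidin-2-one
Product: 24 (3S)-3-methylpent-4-enoic acid, via peroxy acid 23 (not isolated)
Conditions: LiOH, H2O2, THF–H2O, 0 °C; then Na2SO3; then HCl
Reagents that add atoms: hydrogen peroxide, SMILES OO
Why: Hydroperoxide anion attacks the exocyclic imide carbonyl selectively and sulfite reduces the percarboxylate, while the β-stereocentre is not enolisable and should survive unchanged.

Step 13
Reactants: 18 {(1S,3S,5S)-3-[(2E)-6-methylhepta-2,5-dien-2-yl]-6-oxabicyclo[3.1.0]hexan-1-yl}methanol; 24 (3S)-3-methylpent-4-enoic acid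
Product: 25 {(1S,3S,5S)-3-[(2E)-6-methylhepta-2,5-dien-2-yl]-6-oxabicyclo[3.1.0]hexan-1-yl}methyl (3S)-3-methylpent-4-enoate
Conditions: DCC, DMAP (cat.), CH2Cl2, 0 °C → rt
Reagents that add atoms: none
Why: Steglich esterification acylates the primary alcohol under neutral conditions that should leave the epoxide intact.

Step 14
Reactants: 25 {(1S,3S,5S)-3-[(2E)-6-methylhepta-2,5-dien-2-yl]-6-oxabicyclo[3.1.0]hexan-1-yl}methyl (3S)-3-methylpent-4-enoate
Product: 27 (4S,4aS,6S,7aR)-4-[(2R)-but-3-en-2-yl]-7a-hydroxy-6-[(2E)-6-methylhepta-2,5-dien-2-yl]hexahydrocyclopenta[c]pyran-3(1H)-one (cis-fused hydroxy δ-lactone; C4 = C1′, C4a = C5, C6 = C3, C7a = C1), via lithium ester enolate 26 (not isolated)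
Conditions: LiN(SiMe3)2 (1.3 equiv), THF, −78 → 0 °C; then AcOH
Reagents that add atoms: none
Why: LiN(SiMe3)2 deprotonates the ester α-CH2 reversibly and the enolate carbon (future C1′) attacks epoxide carbon C5 anti to the epoxide oxygen in an intramolecular SN2 reaction that breaks C5–O and frees the C1 tertiary alkoxide; the closest known reaction type is the intramolecular alkylation of ester and nitrile anions by epoxides (epoxynitrile-type cyclisation). The ring formed is the δ-lactone O–CH2–C1–C5–C1′–C2′, closed in a 6-(enolendo)-exo-tet mode with respect to the breaking C5–O bond. C5 is set by inversion and is therefore stereospecific from the Sharpless epoxide, which places the C5–C1′ bond cis to the C3 chain and trans to the C1 oxygen. C1′ is set in a chair-like transition state that keeps the but-3-en-2-yl arm pseudo-equatorial on the convex face of the forming cis-fused bicycle, and because it is α to the lactone carbonyl it can also converge to this exo epimer by enolate equilibration before the acid quench. The step needs attack at C5 and not at C1: C1 is fully substituted, and the tether starts at C1 on the face opposite the epoxide oxygen, so the enolate can reach only the backside of C5. The trans relation between the new alkoxide and the lactone arm should prevent translactonisation, which would require a strained trans-fused γ-lactone.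

Step 15
Reactants: 27 cis-fused hydroxy δ-lactone
Product: 28 4-[(2R)-but-3-en-2-yl]-6-[(2E)-6-methylhepta-2,5-dien-2-yl]hexahydrocyclopenta[c]pyran-3,7a(1H)-diol (lactol, ring centres as in 27, anomer mixture at C3)
Conditions: iBu2AlH (2.5 equiv), CH2Cl2, −78 °C
Reagents that add atoms: none
Why: Diisobutylaluminium hydride at −78 °C stops at the aluminium hemiacetal, so the lactone is reduced only to the lactol, the tertiary hydroxyl group consuming one extra equivalent.

Step 16
Reactants: 28 lactol
Product: 29 triol: ring A with OH and CH2OH at C1, the dienyl chain at C3 and, at C5, the chain C1′H[CH(OH)CH=CH2][CH(CH3)CH=CH2] (C1′ and C5′ as in 27, carbinol C2′ as epimer mixture)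
Conditions: CH2=CHMgBr (5 equiv), THF, 0 °C → rt
Reagents that add atoms: vinylmagnesium bromide, SMILES C=C[Mg]Br
Why: The lactol magnesium salt opens to the hydroxy aldehyde, which undergoes Grignard addition of the vinyl group; the new carbinol centre is formed as a mixture that does not matter because it is oxidised in step 18.

Step 17
Reactants: 29 triol
Product: 30 (1R,2S,4S)-1-(hydroxymethyl)-2-[(1S,5R)-2-hydroxy-5-methylcyclopent-3-en-1-yl]-4-[(2E)-6-methylhepta-2,5-dien-2-yl]cyclopentan-1-ol (C2′ epimer mixture)
Conditions: (H2IMes)(PCy3)Cl2Ru=CHPh (second-generation Grubbs catalyst, 5 mol %), CH2Cl2 (5 mM), 40 °C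
Reagents that add atoms: none
Why: Ring-closing metathesis of the two monosubstituted alkenes closes the five-membered ring B with loss of ethylene, the trisubstituted alkenes of the chain being too hindered to compete.

Step 18
Reactants: 30 cyclopentenol triol
Product: 31 (1R,2S,4S)-1-(hydroxymethyl)-4-[(2E)-6-methylhepta-2,5-dien-2-yl]-2-[(1S,5R)-5-methyl-2-oxocyclopent-3-en-1-yl]cyclopentan-1-ol
Conditions: MnO2 (activated, excess), CH2Cl2, rt
Reagents that add atoms: none
Why: Activated manganese dioxide oxidises allylic alcohols selectively, so only the cyclopentenol should become the enone, and the neutral conditions should not epimerise C1′.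

Step 19
Reactants: 31 enone diol
Product: 32 [(1R,2S,4S)-1-hydroxy-4-[(2E)-6-methylhepta-2,5-dien-2-yl]-2-[(1S,5R)-5-methyl-2-oxocyclopent-3-en-1-yl]cyclopentyl]methyl acetate
Conditions: Ac2O, pyridine, CH2Cl2, 0 °C
Reagents that add atoms: acetic anhydride, SMILES CC(=O)OC(C)=O
Why: Acetylation in pyridine without a stronger acyl-transfer catalyst should occur only at the primary hydroxyl group, the tertiary one being unreactive.

Step 20
Reactants: 32 acetate with skipped diene
Product: 33 [(1R,2S,4S)-1-hydroxy-4-[(2E,4E)-6-hydroperoxy-6-methylhepta-2,4-dien-2-yl]-2-[(1S,5R)-5-methyl-2-oxocyclopent-3-en-1-yl]cyclopentyl]methyl acetate (CNP0204569.2)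
Conditions: O2, visible light, tetraphenylporphyrin (cat.), CH2Cl2, −20 °C, stopped at partial conversion; preparative HPLC
Reagents that add atoms: dioxygen (as singlet oxygen), SMILES O=O
Why: Schenck ene reaction, in which singlet oxygen adds to the terminal trisubstituted alkene and abstracts a doubly allylic hydrogen on its more substituted side (cis effect), so the double bond moves into conjugation with E geometry and the hydroperoxide ends on the tertiary carbon, the enone being too electron-poor to react.

**Compound list**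

1 | (+)-limonene 1,2-oxide, (4R), cis/trans mixture | CC12CC[C@H](CC1O2)C(C)=C | starting material
2 | limonene-1,2-diol, (4R) (not isolated) | CC1(O)CC[C@H](CC1O)C(C)=C | intermediate
3 | (3R)-6-oxo-3-(prop-1-en-2-yl)heptanal | O=CC[C@@H](CCC(C)=O)C(C)=C | intermediate
4 | aldol adduct, 1-[2-hydroxy-4-(prop-1-en-2-yl)cyclopentyl]ethan-1-one (not isolated) | CC(=O)C1C(O)C[C@@H](C1)C(C)=C | intermediate
5 | 1-[(4S)-4-(prop-1-en-2-yl)cyclopent-1-en-1-yl]ethan-1-one | CC(=O)C1=CC[C@@H](C1)C(C)=C | intermediate
6 | 2,2,2-tribromo-1-[(4S)-4-(prop-1-en-2-yl)cyclopent-1-en-1-yl]ethan-1-one (not isolated) | BrC(Br)(Br)C(=O)C1=CC[C@@H](C1)C(C)=C | intermediate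
7 | (4S)-4-(prop-1-en-2-yl)cyclopent-1-ene-1-carboxylic acid | OC(=O)C1=CC[C@@H](C1)C(C)=C | intermediate
8 | methyl (4S)-4-(prop-1-en-2-yl)cyclopent-1-ene-1-carboxylate | COC(=O)C1=CC[C@@H](C1)C(C)=C | intermediate
9 | methyl (4S)-4-(3-methyl-1,2,4-trioxolan-3-yl)cyclopent-1-ene-1-carboxylate (not isolated) | COC(=O)C1=CC[C@@H](C1)C2(C)OCOO2 | intermediate
10 | methyl (4S)-4-acetylcyclopent-1-ene-1-carboxylate | COC(=O)C1=CC[C@@H](C1)C(C)=O | intermediate
11 | terminal lithium enolate of 10 (not isolated) | COC(=O)C1=CC[C@@H](C1)C(=C)O[Li] | intermediate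
12 | methyl (4S)-4-{1-[(diethoxyphosphoryl)oxy]ethenyl}cyclopent-1-ene-1-carboxylate | COC(=O)C1=CC[C@@H](C1)C(=C)OP(=O)(OCC)OCC | intermediate
13 | diethyl 1-[(1S)-3-(hydroxymethyl)cyclopent-3-en-1-yl]ethenyl phosphate | OCC1=CC[C@@H](C1)C(=C)OP(=O)(OCC)OCC | intermediate
14 | [(4S)-4-ethynylcyclopent-1-en-1-yl]methanol | OCC1=CC[C@@H](C1)C#C | intermediate
15 | prenyl bromide | CC(C)=CCBr | starting material
16 | (E)-alkenyl(dimethyl)alane of 14 as its dimethylaluminium alkoxide (not isolated) | C[Al](C)OCC1=CC[C@@H](C1)/C(C)=C/[Al](C)C | intermediate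
17 | {(4S)-4-[(2E)-6-methylhepta-2,5-dien-2-yl]cyclopent-1-en-1-yl}methanol | OCC1=CC[C@@H](C1)/C(C)=C/CC=C(C)C | intermediate
18 | {(1S,3S,5S)-3-[(2E)-6-methylhepta-2,5-dien-2-yl]-6-oxabicyclo[3.1.0]hexan-1-yl}methanol | OC[C@@]1(O2)C[C@@H](/C(C)=C/CC=C(C)C)C[C@@H]12 | intermediate
19 | racemic 3-methylpent-4-enoic acid | C=CC(C)CC(=O)O | starting material
20 | (S)-4-benzyloxazolidin-2-one | O=C1N[C@@H](Cc2ccccc2)CO1 | starting material
21 | 3-methylpent-4-enoic pivalic anhydride, racemic (not isolated) | C=CC(C)CC(=O)OC(=O)C(C)(C)C | intermediate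
22 | (4S)-4-benzyl-3-[(3S)-3-methylpent-4-enoyl]oxazolidin-2-one | C=C[C@@H](C)CC(=O)N1[C@@H](Cc2ccccc2)COC1=O | intermediate
23 | (3S)-3-methylpent-4-eneperoxoic acid, as lithium salt (not isolated) | C=C[C@@H](C)CC(=O)OO | intermediate
24 | (3S)-3-methylpent-4-enoic acid | C=C[C@@H](C)CC(=O)O | intermediate
25 | {(1S,3S,5S)-3-[(2E)-6-methylhepta-2,5-dien-2-yl]-6-oxabicyclo[3.1.0]hexan-1-yl}methyl (3S)-3-methylpent-4-enoate | C=C[C@@H](C)CC(=O)OC[C@@]1(O2)C[C@@H](/C(C)=C/CC=C(C)C)C[C@@H]12 | intermediate
26 | lithium enolate of ester 25 (not isolated) | C=C[C@@H](C)C=C(O[Li])OC[C@@]1(O2)C[C@@H](/C(C)=C/CC=C(C)C)C[C@@H]12 | intermediate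
27 | (4S,4aS,6S,7aR)-4-[(2R)-but-3-en-2-yl]-7a-hydroxy-6-[(2E)-6-methylhepta-2,5-dien-2-yl]hexahydrocyclopenta[c]pyran-3(1H)-one | O=C1OC[C@@]2(O)C[C@@H](/C(C)=C/CC=C(C)C)C[C@H]2[C@@H]1[C@H](C)C=C | intermediate
28 | lactol of 27 (anomer mixture) | OC1OC[C@@]2(O)C[C@@H](/C(C)=C/CC=C(C)C)C[C@H]2[C@@H]1[C@H](C)C=C | intermediate
29 | triol with C1′ bearing CH(OH)CH=CH2 and CH(CH3)CH=CH2 (C2′ epimer mixture) | OC[C@@]1(O)C[C@@H](/C(C)=C/CC=C(C)C)C[C@H]1[C@@H](C(O)C=C)[C@H](C)C=C | intermediate
30 | (1R,2S,4S)-1-(hydroxymethyl)-2-[(1S,5R)-2-hydroxy-5-methylcyclopent-3-en-1-yl]-4-[(2E)-6-methylhepta-2,5-dien-2-yl]cyclopentan-1-ol (C2′ epimer mixture) | OC[C@@]1(O)C[C@@H](/C(C)=C/CC=C(C)C)C[C@H]1[C@H]2C(O)C=C[C@H]2C | intermediate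
31 | (1R,2S,4S)-1-(hydroxymethyl)-4-[(2E)-6-methylhepta-2,5-dien-2-yl]-2-[(1S,5R)-5-methyl-2-oxocyclopent-3-en-1-yl]cyclopentan-1-ol | OC[C@@]1(O)C[C@@H](/C(C)=C/CC=C(C)C)C[C@H]1[C@H]2C(=O)C=C[C@H]2C | intermediate
32 | [(1R,2S,4S)-1-hydroxy-4-[(2E)-6-methylhepta-2,5-dien-2-yl]-2-[(1S,5R)-5-methyl-2-oxocyclopent-3-en-1-yl]cyclopentyl]methyl acetate | CC(=O)OC[C@@]1(O)C[C@@H](/C(C)=C/CC=C(C)C)C[C@H]1[C@H]2C(=O)C=C[C@H]2C | intermediate
33 | [(1R,2S,4S)-1-hydroxy-4-[(2E,4E)-6-hydroperoxy-6-methylhepta-2,4-dien-2-yl]-2-[(1S,5R)-5-methyl-2-oxocyclopent-3-en-1-yl]cyclopentyl]methyl acetate | CC(=O)OC[C@@]1(O)C[C@@H](/C(C)=C/C=C/C(C)(C)OO)C[C@H]1[C@H]1C(=O)C=C[C@H]1C | target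

**Step count and risks**

Total step count: 20. Longest linear sequence: 18 steps (steps 1–10 and 13–20, from 1 to 33).

Steps most likely to fail:

1. Step 14. The unstabilised ester enolate may be lost to ketene formation or intermolecular Claisen condensation before it reaches C5, or the ring may close with poor control at C1′. The fallback sets out from 24 and 18 and comes back at 27. Acid 24 is sulfenylated at C2 through its dianion (LiN(iPr)2, then PhSSPh) to give (3R)-3-methyl-2-(phenylsulfanyl)pent-4-enoic acid F1. Esterification with epoxy alcohol 18 (DCC, DMAP) gives the α-(phenylsulfanyl) ester F2. Its sulfur-stabilised, long-lived enolate (LiN(SiMe3)2, THF) should open the epoxide at C5 in the same six-membered mode to give the α-(phenylsulfanyl) lactone F3. Reductive desulfurisation with SmI2 (THF–MeOH, −78 °C), followed by brief equilibration of C1′ with DBU, returns lactone 27.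

2. Step 20. Singlet oxygen may not discriminate between the two trisubstituted alkenes, nor between the methylene and methyl hydrogens of the terminal one, and the diene product can be oxidised further, so the hydroperoxide is expected as one component of a mixture. The fallback sets out from 32 and comes back at 33 without any new isolated compound (F0). It is a peroxyl-radical chain autoxidation (O2, di-tert-butyl hyponitrite as initiator, N-methylbenzohydroxamic acid as hydrogen-atom shuttle, benzene, 30 °C). This abstracts only the doubly allylic hydrogen, and oxygen should then add to the pentadienyl radical preferentially at the less hindered CMe2 terminus. The products are thereby limited to the two conjugated tertiary hydroperoxides, from which 33 is separated.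

3. Step 16. The hindered lactol may open slowly, and the transient α-branched aldehyde may enolise under the Grignard reagent, with loss of the C1′ configuration or low conversion. The fallback sets out from 27 and comes back at 31. Aminolysis of lactone 27 (MeONHMe·HCl, AlMe3, CH2Cl2) gives the N-methoxy-N-methylamide diol F4, which is protected (2-methoxypropene, PPTS) as its acetonide F5. Vinylmagnesium bromide then gives the vinyl ketone F6 without passing through an aldehyde. Ring-closing metathesis with (H2IMes)(PCy3)Cl2Ru=CHPh (second-generation Grubbs catalyst) gives the acetonide-protected cyclopentenone F7, and aqueous acetic acid removes the acetonide to give 31.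

**Further compounds**

F1 | step 14 | (3R)-3-methyl-2-(phenylsulfanyl)pent-4-enoic acid (C2 epimer mixture) | C=C[C@@H](C)C(Sc1ccccc1)C(=O)O
F2 | step 14 | {(1S,3S,5S)-3-[(2E)-6-methylhepta-2,5-dien-2-yl]-6-oxabicyclo[3.1.0]hexan-1-yl}methyl (3R)-3-methyl-2-(phenylsulfanyl)pent-4-enoate | C=C[C@@H](C)C(Sc3ccccc3)C(=O)OC[C@@]1(O2)C[C@@H](/C(C)=C/CC=C(C)C)C[C@@H]12
F3 | step 14 | α-(phenylsulfanyl) analogue of lactone 27 (PhS on C1′) | O=C1OC[C@@]2(O)C[C@@H](/C(C)=C/CC=C(C)C)C[C@H]2C1(Sc3ccccc3)[C@H](C)C=C
F0 | step 20 | none | none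
F4 | step 16 | N-methoxy-N-methylamide diol from ring opening of 27 | OC[C@@]1(O)C[C@@H](/C(C)=C/CC=C(C)C)C[C@H]1[C@@H](C(=O)N(C)OC)[C@H](C)C=C
F5 | step 16 | acetonide of F4 (spiro 2,2-dimethyl-1,3-dioxolane at C1) | CC1(C)OC[C@@]2(O1)C[C@@H](/C(C)=C/CC=C(C)C)C[C@H]2[C@@H](C(=O)N(C)OC)[C@H](C)C=C
F6 | step 16 | vinyl ketone from F5 | CC1(C)OC[C@@]2(O1)C[C@@H](/C(C)=C/CC=C(C)C)C[C@H]2[C@@H](C(=O)C=C)[C@H](C)C=C
F7 | step 16 | acetonide of enone diol 31 | CC1(C)OC[C@@]2(O1)C[C@@H](/C(C)=C/CC=C(C)C)C[C@H]2[C@H]3C(=O)C=C[C@H]3C
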